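**Retrosynthetic overview**
1. C40 = ring C10 unit (C1–C7) + crocetindialdehyde (C20, C8–C8') + open-chain C10 unit (C7'–C1'); Wittig at C7=C8 first, then Wittig at C7'=C8' (carotenoid numbering throughout).
2. Ring end: phosphonium salt ← triol ← cis-fused cyclic carbonate ← (3S,4R)-oxirane ← ethyl safranate, by chiral-dioxirane epoxidation of the C3=C4 bond (sets C3 and C4; proposed new substrate class).
3. Open-chain end: dienyl phosphonium salt ← vinyl carbinol ← (2'S)-diol enone ← (S)-oxirane ← 6-methylhepta-3,5-dien-2-one, by Shi epoxidation (sets C2').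
4. Rings: the carbocycle is bought with ethyl safranate and none is built. Heterocycles form in the order oxirane (step 1), then cyclic carbonate (step 2, opened in step 3) on the ring branch, and oxirane (step 6, opened in step 7) on the open-chain branch.

Assumption: the target is the all-E (3S,4R,2'S) tetrol as drawn; ethyl safranate, crocetindialdehyde, (3E)-6-methylhepta-3,5-dien-2-one and both sugar-derived ketone catalysts are taken as purchasable.

**Route**

Step 1
Reactants: 1 ethyl safranate (ethyl 2,6,6-trimethylcyclohexa-1,3-diene-1-carboxylate)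
Product: 2 ethyl (1R,6S)-2,4,4-trimethyl-7-oxabicyclo[4.1.0]hept-2-ene-3-carboxylate
Conditions: Shi's D-glucose-derived N-(4-tolyl) spiro-oxazolidinone ketone (25 mol%), KHSO5 (as 2KHSO5·KHSO4·K2SO4, 1.8 equiv), K2CO3, Bu4NHSO4 (5 mol%), DME/CH2(OMe)2–aq. K2CO3/AcOH buffer (pH 8), −10 °C
Reagents that add atoms: potassium peroxymonosulfate, [K+].OOS(=O)(=O)[O-]
Why: Proposed new method: the dioxirane formed from the chiral ketone and KHSO5 should transfer oxygen only to the cis-disubstituted C3=C4 bond, because the tetrasubstituted C5=C6 bond is deactivated by the ester and shielded by the gem-dimethyl group, and the spiro transition state that places the conjugating C5=C6 unit beside the oxazolidinone (the position taken by the aryl group of 1,2-dihydronaphthalene or cis-β-methylstyrene in the known cases) leads to the (3S,4R)-oxide, so that C3 and C4 are set together; the closest known reaction type is the Shi epoxidation of conjugated cis-olefins and the distal-selective Shi mono-epoxidation of acyclic dienoates, neither of which has been shown on a cyclohexa-1,3-diene-1-carboxylate.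

Step 2
Reactants: 2 ethyl (1R,6S)-2,4,4-trimethyl-7-oxabicyclo[4.1.0]hept-2-ene-3-carboxylate
Product: 3 ethyl (3aR,7aS)-4,6,6-trimethyl-2-oxo-3a,6,7,7a-tetrahydro-1,3-benzodioxole-5-carboxylate
Conditions: CO2 (2 MPa), Bu4NBr (10 mol%), neat, 80 °C
Reagents that add atoms: carbon dioxide, O=C=O
Why: Halide-catalysed coupling of CO2 to an oxirane (cyclic carbonate synthesis): bromide opens the oxirane with inversion, the alkoxide takes up CO2 and the carbonate oxygen displaces bromide with a second inversion, so both C–O bonds keep their configuration and the cis-fused (3S,4R)-carbonate results.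

Step 3
Reactants: 3 ethyl (3aR,7aS)-4,6,6-trimethyl-2-oxo-3a,6,7,7a-tetrahydro-1,3-benzodioxole-5-carboxylate
Product: 4 (1S,2R)-4-(hydroxymethyl)-3,5,5-trimethylcyclohex-3-ene-1,2-diol
Conditions: LiAlH4 (3 equiv), THF, 0 °C → rt; aqueous work-up
Reagents that add atoms: none
Why: LiAlH4 reduction: 1,2-hydride addition turns the hindered conjugated ester into the primary allylic alcohol and cleaves the carbonate to the cis-diol without breaking a C–O bond at C3 or C4.

Step 4
Reactants: 4 (1S,2R)-4-(hydroxymethyl)-3,5,5-trimethylcyclohex-3-ene-1,2-diol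
Product: 6 {[(3R,4S)-3,4-dihydroxy-2,6,6-trimethylcyclohex-1-en-1-yl]methyl}triphenylphosphonium bromide, via allylic bromide 5 (not isolated)
Conditions: CBr4 (1.1 equiv), PPh3 (2.3 equiv), CH2Cl2, −20 → 0 °C; then MeCN, 40 °C
Reagents that add atoms: tetrabromomethane, BrC(Br)(Br)Br; triphenylphosphine, c1ccc(cc1)P(c1ccccc1)c1ccccc1
Why: Appel bromination attacks the unhindered primary allylic hydroxyl far faster than the two flanked secondary ones and passes through no allyl cation, and the excess PPh3 then quaternises the allylic bromide by SN2, so C3 and C4 are untouched.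

Step 5
Reactants: 6 {[(3R,4S)-3,4-dihydroxy-2,6,6-trimethylcyclohex-1-en-1-yl]methyl}triphenylphosphonium bromide; 7 crocetindialdehyde ((2E,4E,6E,8E,10E,12E,14E)-2,6,11,15-tetramethylhexadeca-2,4,6,8,10,12,14-heptaenedial)
Product: 10 (3S,4R)-3,4-dihydroxy-8'-apo-β-caroten-8'-al, via ring ylide 8 (not isolated), via 7Z isomer 9 (not isolated)
Conditions: 7 (3 equiv, excess recovered), NaOMe (1.2 equiv, added over 1 h), CH2Cl2/MeOH, −10 °C → rt; then I2 (1 mol%), CH2Cl2, daylight, rt
Reagents that add atoms: none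
Why: Wittig olefination: the allylic ylide is generated slowly in the presence of excess dialdehyde so that it is trapped as the mono-adduct before it can lose hydroxide, and iodine-catalysed isomerisation turns the strained 7Z olefin into the 7E isomer.

Step 6
Reactants: 11 (3E)-6-methylhepta-3,5-dien-2-one
Product: 12 (3E)-4-[(2S)-3,3-dimethyloxiran-2-yl]but-3-en-2-one
Conditions: 1,2:4,5-di-O-isopropylidene-β-L-erythro-2,3-hexodiulo-2,6-pyranose (L-series Shi ketone, 30 mol%), KHSO5 (as 2KHSO5·KHSO4·K2SO4, 1.4 equiv), K2CO3, Bu4NHSO4 (4 mol%), MeCN/CH2(OMe)2–aq. Na2B4O7 buffer (pH 10.5), 0 °C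
Reagents that add atoms: potassium peroxymonosulfate, [K+].OOS(=O)(=O)[O-]
Why: Shi epoxidation: the chiral dioxirane attacks only the electron-rich distal trisubstituted olefin (the enone olefin is deactivated) through the spiro transition state, and the L-configured ketone delivers oxygen to the face that gives the (S)-oxirane carbon, which becomes C2'.

Step 7
Reactants: 12 (3E)-4-[(2S)-3,3-dimethyloxiran-2-yl]but-3-en-2-one
Product: 13 (3E,5S)-5,6-dihydroxy-6-methylhept-3-en-2-one
Conditions: HClO4 (5 mol%), THF/H2O (3:1), 0 °C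
Reagents that add atoms: water, O
Why: Acid-catalysed epoxide hydrolysis: water enters at the tertiary carbon (C1'), whereas the allylic C2' position is deactivated by the enone, so the C2'–O bond is never broken and the (S) configuration is kept.

Step 8
Reactants: 13 (3E,5S)-5,6-dihydroxy-6-methylhept-3-en-2-one; 14 vinylmagnesium bromide
Product: 15 (4E,6S)-3,7-dimethylocta-1,4-diene-3,6,7-triol (both C3 epimers)
Conditions: CH2=CHMgBr (3.5 equiv), THF, −20 → 0 °C; aqueous work-up
Reagents that add atoms: none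
Why: Grignard 1,2-addition to the methyl enone after deprotonation of the two hydroxyls, as in the vinylation of ionones; the new tertiary carbinol forms as both epimers, which is of no consequence because this centre becomes sp2 in step 9.

Step 9
Reactants: 15 (4E,6S)-3,7-dimethylocta-1,4-diene-3,6,7-triol
Product: 16 [(2E,4E,6S)-6,7-dihydroxy-3,7-dimethylocta-2,4-dien-1-yl]triphenylphosphonium bromide
Conditions: PPh3·HBr (1.05 equiv), MeOH, 0 °C → rt; crystallise
Reagents that add atoms: triphenylphosphine hydrobromide, [Br-].c1ccc(cc1)[PH+](c1ccccc1)c1ccccc1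
Why: Acid-promoted allylic transposition used for carotenoid Wittig salts: the tertiary doubly allylic alcohol ionises to a pentadienyl cation that PPh3 captures at the primary terminus, while the secondary C2' alcohol next to an oxygen-bearing carbon does not ionise under these conditions.

Step 10
Reactants: 10 (3S,4R)-3,4-dihydroxy-8'-apo-β-caroten-8'-al; 16 [(2E,4E,6S)-6,7-dihydroxy-3,7-dimethylocta-2,4-dien-1-yl]triphenylphosphonium bromide
Product: 19 (3S,4R,2'S)-3',4'-didehydro-1',2'-dihydro-β,ψ-carotene-3,4,1',2'-tetrol (CNP0343898.1), via acyclic ylide 17 (not isolated), via 7'Z isomer 18 (not isolated)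
Conditions: 16 (1.5 equiv), NaOMe (1.6 equiv, added over 1 h), CH2Cl2/MeOH, −10 °C → rt; then EtOAc, reflux, N2, dark; crystallise
Reagents that add atoms: none
Why: Wittig olefination of the apocarotenal with the dienyl ylide (the C30 + C10 union customary for carotenoids with an open-chain end), with base again added slowly to the mixture, followed by thermal isomerisation of the hindered 7'Z olefin to the all-E tetrol; no stereocentre is involved.

**Compound list**
1 | ethyl safranate, ethyl 2,6,6-trimethylcyclohexa-1,3-diene-1-carboxylate | CC1=C(C(=O)OCC)C(C)(C)CC=C1 | starting material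
2 | ethyl (1R,6S)-2,4,4-trimethyl-7-oxabicyclo[4.1.0]hept-2-ene-3-carboxylate ((3S,4R)-oxide in carotenoid numbering) | CC1=C(C(=O)OCC)C(C)(C)C[C@@H]2O[C@H]12 | intermediate
3 | ethyl (3aR,7aS)-4,6,6-trimethyl-2-oxo-3a,6,7,7a-tetrahydro-1,3-benzodioxole-5-carboxylate (cis-fused carbonate) | CC1=C(C(=O)OCC)C(C)(C)C[C@@H]2OC(=O)O[C@H]12 | intermediate
4 | (1S,2R)-4-(hydroxymethyl)-3,5,5-trimethylcyclohex-3-ene-1,2-diol | CC1=C(CO)C(C)(C)C[C@H](O)[C@@H]1O | intermediate
5 | (1S,2R)-4-(bromomethyl)-3,5,5-trimethylcyclohex-3-ene-1,2-diol | CC1=C(CBr)C(C)(C)C[C@H](O)[C@@H]1O | intermediate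
6 | {[(3R,4S)-3,4-dihydroxy-2,6,6-trimethylcyclohex-1-en-1-yl]methyl}triphenylphosphonium bromide | CC1=C(C[P+](c2ccccc2)(c2ccccc2)c2ccccc2)C(C)(C)C[C@H](O)[C@@H]1O.[Br-] | intermediate
7 | crocetindialdehyde, (2E,4E,6E,8E,10E,12E,14E)-2,6,11,15-tetramethylhexadeca-2,4,6,8,10,12,14-heptaenedial | O=C/C(C)=C/C=C/C(C)=C/C=C/C=C(C)/C=C/C=C(C)/C=O | starting material
8 | ring ylide, {[(3R,4S)-3,4-dihydroxy-2,6,6-trimethylcyclohex-1-en-1-yl]methylidene}triphenylphosphorane | CC1=C(C=P(c2ccccc2)(c2ccccc2)c2ccccc2)C(C)(C)C[C@H](O)[C@@H]1O | intermediate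
9 | (7Z)-isomer of 10 | CC1=C(\C=C/C(C)=C/C=C/C(C)=C/C=C/C=C(C)/C=C/C=C(C)/C=O)C(C)(C)C[C@H](O)[C@@H]1O | intermediate
10 | (3S,4R)-3,4-dihydroxy-8'-apo-β-caroten-8'-al, (2E,4E,6E,8E,10E,12E,14E,16E)-17-[(3R,4S)-3,4-dihydroxy-2,6,6-trimethylcyclohex-1-en-1-yl]-2,6,11,15-tetramethylheptadeca-2,4,6,8,10,12,14,16-octaenal | CC1=C(/C=C/C(C)=C/C=C/C(C)=C/C=C/C=C(C)/C=C/C=C(C)/C=O)C(C)(C)C[C@H](O)[C@@H]1O | intermediate
11 | (3E)-6-methylhepta-3,5-dien-2-one | CC(=O)/C=C/C=C(C)C | starting material
12 | (3E)-4-[(2S)-3,3-dimethyloxiran-2-yl]but-3-en-2-one | CC(=O)/C=C/[C@@H]1OC1(C)C | intermediate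
13 | (3E,5S)-5,6-dihydroxy-6-methylhept-3-en-2-one | CC(=O)/C=C/[C@H](O)C(C)(C)O | intermediate
14 | vinylmagnesium bromide | C=C[Mg]Br | starting material
15 | (4E,6S)-3,7-dimethylocta-1,4-diene-3,6,7-triol (both C3 epimers) | C=CC(C)(O)/C=C/[C@H](O)C(C)(C)O | intermediate
16 | [(2E,4E,6S)-6,7-dihydroxy-3,7-dimethylocta-2,4-dien-1-yl]triphenylphosphonium bromide | C(/C=C(C)/C=C/[C@H](O)C(C)(C)O)[P+](c1ccccc1)(c1ccccc1)c1ccccc1.[Br-] | intermediate
17 | acyclic ylide, [(2E,4E,6S)-6,7-dihydroxy-3,7-dimethylocta-2,4-dien-1-ylidene]triphenylphosphorane | C(/C=C(C)/C=C/[C@H](O)C(C)(C)O)=P(c1ccccc1)(c1ccccc1)c1ccccc1 | intermediate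
18 | (7'Z)-isomer of 19 | CC1=C(/C=C/C(C)=C/C=C/C(C)=C/C=C/C=C(C)/C=C/C=C(C)/C=C\C=C(C)\C=C\[C@H](O)C(C)(C)O)C(C)(C)C[C@H](O)[C@@H]1O | intermediate
19 | (3S,4R,2'S)-3',4'-didehydro-1',2'-dihydro-β,ψ-carotene-3,4,1',2'-tetrol, all-E (CNP0343898.1) | CC1=C(/C=C/C(C)=C/C=C/C(C)=C/C=C/C=C(C)/C=C/C=C(C)/C=C/C=C(C)/C=C/[C@H](O)C(C)(C)O)C(C)(C)C[C@H](O)[C@@H]1O | target

**Step count and risks**

Total steps: 10 (ring branch steps 1–5, open-chain branch steps 6–9, union step 10). Longest linear sequence: 6 steps (1, 2, 3, 4, 5, 10).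

Steps most likely to fail:

Step 1 (the proposed epoxidation): site selectivity or enantioselectivity may fall short on this untested cyclic diene ester. The fallback sets out from 1 and comes back at 2. It is a Jacobsen–Katsuki epoxidation with (R,R)-N,N'-bis(3,5-di-tert-butylsalicylidene)-1,2-cyclohexanediaminomanganese chloride (4 mol%), NaOCl and 4-phenylpyridine N-oxide in CH2Cl2 at 0 °C. This manganese-oxo oxygen transfer is established for cis-disubstituted olefins conjugated to an alkene, cyclic 1,3-dienes included. The (R,R) complex is chosen by analogy with indene, where the (S,S) complex gives the (1S,2R)-oxide. It makes no compound outside the list (F0).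

Step 5 (Wittig reaction of the hindered, hydroxylated ring ylide): the ylide may react sluggishly or eliminate the C4 hydroxyl. The fallback sets out from 4 and comes back at 10, and replaces the Wittig reaction by a Julia–Kocienski olefination. Mitsunobu thioetherification of the primary allylic hydroxyl of 4 with 1-phenyl-1H-tetrazole-5-thiol (PPh3, DIAD, THF, 0 °C) gives 5-({[(3R,4S)-3,4-dihydroxy-2,6,6-trimethylcyclohex-1-en-1-yl]methyl}sulfanyl)-1-phenyl-1H-tetrazole F1. Oxidation with H2O2 and (NH4)6Mo7O24 in EtOH at 0 °C gives 5-({[(3R,4S)-3,4-dihydroxy-2,6,6-trimethylcyclohex-1-en-1-yl]methyl}sulfonyl)-1-phenyl-1H-tetrazole F2. Its potassium derivative (KN(SiMe3)2, 3.1 equiv, THF/DME, −78 °C) adds to excess 7 and collapses by Smiles rearrangement to the 7E olefin 10.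

Step 9 (acid-mediated salt formation beside a free allylic diol): the C2' alcohol could ionise or the hydroxyls could trap the cation. The fallback sets out from 13 and comes back at 16, and generates no cation. Horner–Wadsworth–Emmons reaction of 13 with triethyl phosphonoacetate (NaH, THF, 0 °C → rt) gives ethyl (2E,4E,6S)-6,7-dihydroxy-3,7-dimethylocta-2,4-dienoate F3, the 2Z isomer being removed by chromatography. Reduction with i-Bu2AlH (CH2Cl2, −78 °C) gives (2E,4E,6S)-3,7-dimethylocta-2,4-diene-1,6,7-triol F4. Appel bromination and quaternisation as in step 4 (CBr4, PPh3, CH2Cl2, −20 °C; then MeCN, 40 °C) give 16.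

**Further compounds**
F0 | step 1 | none | none
F1 | step 5 | 5-({[(3R,4S)-3,4-dihydroxy-2,6,6-trimethylcyclohex-1-en-1-yl]methyl}sulfanyl)-1-phenyl-1H-tetrazole | CC1=C(CSc2nnnn2-c2ccccc2)C(C)(C)C[C@H](O)[C@@H]1O
F2 | step 5 | 5-({[(3R,4S)-3,4-dihydroxy-2,6,6-trimethylcyclohex-1-en-1-yl]methyl}sulfonyl)-1-phenyl-1H-tetrazole | CC1=C(CS(=O)(=O)c2nnnn2-c2ccccc2)C(C)(C)C[C@H](O)[C@@H]1O
F3 | step 9 | ethyl (2E,4E,6S)-6,7-dihydroxy-3,7-dimethylocta-2,4-dienoate | CCOC(=O)/C=C(C)/C=C/[C@H](O)C(C)(C)O
F4 | step 9 | (2E,4E,6S)-3,7-dimethylocta-2,4-diene-1,6,7-triol | OC/C=C(C)/C=C/[C@H](O)C(C)(C)O
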